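**Retrosynthetic overview**

1. Ring names: ring A is the fused dimethoxybenzene ring (C4a–C8a), ring B the saturated ring (C1–C4), ring C the pendant 3,4-dimethoxyphenyl group on C1. Ring B is the only ring that has to be built and is closed last.
2. Key disconnection: the ring C–C1 bond and the C1–C8a bond are cut together, back to veratrole and an open-chain α-branched 4-arylbutanal. Forward, one acid-catalysed tandem Friedel–Crafts operation closes ring B, joins ring C to C1 and sets C1.
3. Enabling feature: C1 is bonded to C8a, which is para to the C6 methoxy of ring A. C8a can therefore close ring B onto a C1 carbonyl, and the C1 cation that follows is a para-methoxybenzylic (quinone-methide-like) ion. Ring C is attached para to a methoxy, the innate site of veratrole, and the cis C2/C3 methyls both shield the same face of the cation.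
4. The chain C1–C2(Me)–C3(Me)–C4 is a masked meso-2,3-dimethylsuccinic acid. Desymmetrising methanolysis of its anhydride sets C2 and C3; the acid end becomes C4 (reduction, lactone, iodide, Negishi coupling to ring A) and the ester end becomes the C1 aldehyde.

Key step: step 7

Remark: (DHQ)2AQN is assumed to deliver the (2S,3R) half-ester; if the sense of induction is the opposite, the pseudo-enantiomeric (DHQD)2AQN is used instead.

**Route**

Step 1
Reactants: 1 meso-2,3-dimethylsuccinic acid
Product: 2 (3R,4S)-3,4-dimethyloxolane-2,5-dione (cis, meso anhydride)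
Conditions: AcCl (neat), reflux; evaporation
Reagents that add atoms: none
Why: Cyclodehydration of a succinic acid to its five-membered anhydride by acetyl chloride (mixed anhydride, then ring closure); no base is present, so the cis (meso) relationship of the methyls should be kept.

Step 2
Reactants: 2 (3R,4S)-3,4-dimethyloxolane-2,5-dione
Product: 3 (2S,3R)-4-methoxy-2,3-dimethyl-4-oxobutanoic acid
Conditions: MeOH (10 equiv), (DHQ)2AQN (10 mol %), Et2O, −20 °C
Reagents that add atoms: methanol, CO
Why: Cinchona-alkaloid-catalysed enantioselective methanolysis of a meso anhydride (desymmetrisation); the catalyst selects one of the two enantiotopic carbonyl groups and so fixes both methyl-bearing centres (later C2 and C3) in one event.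

Step 3
Reactants: 3 (2S,3R)-4-methoxy-2,3-dimethyl-4-oxobutanoic acid
Product: 5 (3R,4S)-3,4-dimethyloxolan-2-one, via hydroxy ester 4 (not isolated)
Conditions: BH3·SMe2 (1.1 equiv), THF, 0 → 20 °C; H2O; then TsOH·H2O (cat.), CH2Cl2, 20 °C
Reagents that add atoms: none
Why: Chemoselective borane reduction of the free carboxylic acid in the presence of the methyl ester, followed by acid-catalysed lactonisation of the γ-hydroxy ester; neither stereocentre is touched and the two chain ends stay differentiated.

Step 4
Reactants: 5 (3R,4S)-3,4-dimethyloxolan-2-one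
Product: 8 methyl (2R,3S)-4-iodo-2,3-dimethylbutanoate, via silyl ester 6 (not isolated), via iodo acid 7 (not isolated)
Conditions: Me3SiI (1.5 equiv), CH2Cl2, 20 °C; then MeOH (excess), 0 → 20 °C
Reagents that add atoms: iodotrimethylsilane, C[Si](C)(C)I; methanol, CO
Why: Silyl iodide cleavage of a lactone (O-silylation, then SN2 attack of iodide at the primary CH2–O carbon), followed by methanolysis of the silyl ester and acid-catalysed esterification; the stereocentres are not involved.

Step 5
Reactants: 8 methyl (2R,3S)-4-iodo-2,3-dimethylbutanoate; 9 4-bromo-1,2-dimethoxybenzene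
Product: 11 methyl (2R,3R)-4-(3,4-dimethoxyphenyl)-2,3-dimethylbutanoate, via alkylzinc iodide 10 (not isolated)
Conditions: Zn dust (activated), LiCl, THF, 30 °C; then 9, Pd(OAc)2 (2 mol %), SPhos (4 mol %), THF, 25 °C
Reagents that add atoms: none
Why: Negishi sp3–sp2 cross-coupling; zinc insertion into the primary C–I bond tolerates the ester, and the palladium/SPhos catalyst should join the primary alkylzinc to the electron-rich aryl bromide (C4–C4a bond) without touching C2 or C3.

Step 6
Reactants: 11 methyl (2R,3R)-4-(3,4-dimethoxyphenyl)-2,3-dimethylbutanoate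
Product: 12 (2R,3R)-4-(3,4-dimethoxyphenyl)-2,3-dimethylbutanal
Conditions: i-Bu2AlH (1.05 equiv), CH2Cl2, −78 °C; aq. Rochelle salt; used at once
Reagents that add atoms: none
Why: Partial reduction of a methyl ester by i-Bu2AlH at −78 °C, where the tetrahedral aluminium hemiacetal persists until hydrolysis; the cold, non-basic conditions should leave the α-stereocentre (C2) intact.

Step 7
Reactants: 12 (2R,3R)-4-(3,4-dimethoxyphenyl)-2,3-dimethylbutanal; 13 1,2-dimethoxybenzene (veratrole)
Product: 16 (1R,2R,3R)-1-(3,4-dimethoxyphenyl)-6,7-dimethoxy-2,3-dimethyl-1,2,3,4-tetrahydronaphthalene, via 1-tetralol 14 (not isolated), via benzylic cation 15 (not isolated)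
Conditions: 13 (5 equiv), Bi(OTf)3 (10 mol %), MeNO2, 0 → 20 °C
Reagents that add atoms: none
Why: Bi(OTf)3 activates the aldehyde of 12 for Friedel–Crafts hydroxyalkylation by the ring A carbon para to a methoxy, which closes ring B in the 6-exo-trig mode (C1–C8a) to 1-tetralol 14; this ionises to the para-methoxybenzylic cation 15, which veratrole 13 attacks through its C4 to form the ring C–C1 bond with loss of water. The closest known reaction types are the acid-catalysed double Friedel–Crafts reaction of an aldehyde with one tethered and one external arene (9-arylfluorenes, 9-arylxanthenes, 4-aryltetralins from Prins/Friedel–Crafts cascades) and the diastereoselective Friedel–Crafts trapping of α-branched benzylic and tetralin-1-yl cations. The new stereocentre C1 is set by substrate control: in either half-chair of 15 the cis C2 and C3 methyls lie on the same face, so the arene should add to the opposite face, giving the 1,2-trans-1,3-trans product; C2 and C3 are carried through from 3. The step needs closure of ring B para rather than ortho to a methoxy (secured by the 3,4-dimethoxy pattern and the crowded alternative site), para attack by 13 (its innate position), and capture of 15 faster than loss of the C2 proton; the excess of 13, the polar non-basic medium and the low temperature are chosen to favour capture.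

**Compound list**

1 | meso-2,3-dimethylsuccinic acid | OC(=O)[C@@H](C)[C@H](C(=O)O)C | starting material
2 | (3R,4S)-3,4-dimethyloxolane-2,5-dione (cis, meso) | O=C1OC(=O)[C@@H](C)[C@H]1C | intermediate
3 | (2S,3R)-4-methoxy-2,3-dimethyl-4-oxobutanoic acid | OC(=O)[C@@H](C)[C@H](C(=O)OC)C | intermediate
4 | methyl (2R,3S)-4-hydroxy-2,3-dimethylbutanoate | OC[C@@H](C)[C@H](C(=O)OC)C | intermediate
5 | (3R,4S)-3,4-dimethyloxolan-2-one | O=C1OC[C@@H](C)[C@H]1C | intermediate
6 | trimethylsilyl (2R,3S)-4-iodo-2,3-dimethylbutanoate | IC[C@@H](C)[C@H](C(=O)O[Si](C)(C)C)C | intermediate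
7 | (2R,3S)-4-iodo-2,3-dimethylbutanoic acid | IC[C@@H](C)[C@H](C(=O)O)C | intermediate
8 | methyl (2R,3S)-4-iodo-2,3-dimethylbutanoate | IC[C@@H](C)[C@H](C(=O)OC)C | intermediate
9 | 4-bromo-1,2-dimethoxybenzene | COc1ccc(Br)cc1OC | starting material
10 | [(2S,3R)-4-methoxy-2,3-dimethyl-4-oxobutyl]zinc iodide | I[Zn]C[C@@H](C)[C@H](C(=O)OC)C | intermediate
11 | methyl (2R,3R)-4-(3,4-dimethoxyphenyl)-2,3-dimethylbutanoate | COc1ccc(C[C@@H](C)[C@H](C(=O)OC)C)cc1OC | intermediate
12 | (2R,3R)-4-(3,4-dimethoxyphenyl)-2,3-dimethylbutanal | COc1ccc(C[C@@H](C)[C@H](C=O)C)cc1OC | intermediate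
13 | 1,2-dimethoxybenzene (veratrole) | COc1ccccc1OC | starting material
14 | (2R,3R)-6,7-dimethoxy-2,3-dimethyl-1,2,3,4-tetrahydronaphthalen-1-ol (C1 epimers) | OC1c2cc(OC)c(OC)cc2C[C@@H](C)[C@H]1C | intermediate
15 | 6,7-dimethoxy-2,3-cis-dimethyl-1,2,3,4-tetrahydronaphthalen-1-yl cation (C2 and C3 configured as in 12) | [CH+]1c2cc(OC)c(OC)cc2C[C@@H](C)[C@H]1C | intermediate
16 | (1R,2R,3R)-1-(3,4-dimethoxyphenyl)-6,7-dimethoxy-2,3-dimethyl-1,2,3,4-tetrahydronaphthalene | COc1ccc([C@@H]2c3cc(OC)c(OC)cc3C[C@@H](C)[C@H]2C)cc1OC | target

**Step count and risks**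

Total steps: 7. Longest linear sequence: 7 steps (1 → 16).

Steps most likely to fail:

1. Step 7. Three processes could go wrong. Cation 15 could lose the C2 proton to the 1,2-dihydronaphthalene and be reprotonated, which would scramble C2. Aldehyde 12 could enolise under acid before ring closure. The aldehyde could be arylated twice by external veratrole before ring B closes. The fallback sets out from 12 (with 9) and comes back at 16. Bromide 9 is converted with Mg in THF into 3,4-dimethoxyphenylmagnesium bromide F1, which is added to 12 at −78 °C to give (2R,3R)-1,4-bis(3,4-dimethoxyphenyl)-2,3-dimethylbutan-1-ol F2 as a mixture of C1 epimers. Treatment of this carbinol with CF3CO2H in CH2Cl2 at 0 °C should ionise it to the ring C-stabilised cation, which closes ring B by intramolecular Friedel–Crafts alkylation (C1–C8a) in a chair-like transition state with the aryl group trans to the C2 methyl, giving 16. Here the cation is trapped intramolecularly, so proton loss should not compete.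

2. Step 6. The ester could be over-reduced to the primary alcohol, and the α-branched aldehyde could epimerise during work-up or storage. The fallback sets out from 11 and comes back at 12. LiAlH4 in THF at 0 °C should reduce the ester fully to (2R,3R)-4-(3,4-dimethoxyphenyl)-2,3-dimethylbutan-1-ol F3, which is oxidised with Dess–Martin periodinane and NaHCO3 in CH2Cl2 at 0 °C to 12 and used directly.

3. Step 4. The γ-iodo ester could return to lactone 5 with loss of iodomethane on concentration or during zinc insertion, and the esterification could stay incomplete. The fallback sets out from 3 and comes back at 11; it makes the C4–ring A bond by acylation instead of alkyl coupling. Acid 3 is converted with EtSH, dicyclohexylcarbodiimide and catalytic 4-(dimethylamino)pyridine in CH2Cl2 at 0 °C into methyl (2R,3S)-4-(ethylsulfanyl)-2,3-dimethyl-4-oxobutanoate F4. A Liebeskind–Srogl coupling of this thioester with 3,4-dimethoxyphenylboronic acid (Pd2(dba)3, tri(2-furyl)phosphine, copper thiophene-2-carboxylate CuO2CC4H3S, THF, 50 °C) should give methyl (2R,3S)-4-(3,4-dimethoxyphenyl)-2,3-dimethyl-4-oxobutanoate F5 under neutral conditions. Ionic hydrogenation of the electron-rich aryl ketone (Et3SiH, CF3CO2H, 0 °C) then removes the carbonyl oxygen to give 11; it is run cold to limit enolisation next to the ketone.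

**Further compounds**

F1 | step 7 | 3,4-dimethoxyphenylmagnesium bromide | COc1ccc([Mg]Br)cc1OC
F2 | step 7 | (2R,3R)-1,4-bis(3,4-dimethoxyphenyl)-2,3-dimethylbutan-1-ol (C1 epimers) | COc1ccc(C[C@@H](C)[C@H](C(O)c2ccc(OC)c(OC)c2)C)cc1OC
F3 | step 6 | (2R,3R)-4-(3,4-dimethoxyphenyl)-2,3-dimethylbutan-1-ol | COc1ccc(C[C@@H](C)[C@H](CO)C)cc1OC
F4 | step 4 | methyl (2R,3S)-4-(ethylsulfanyl)-2,3-dimethyl-4-oxobutanoate | CCSC(=O)[C@@H](C)[C@H](C(=O)OC)C
F5 | step 4 | methyl (2R,3S)-4-(3,4-dimethoxyphenyl)-2,3-dimethyl-4-oxobutanoate | COc1ccc(C(=O)[C@@H](C)[C@H](C(=O)OC)C)cc1OC
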